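**Retrosynthetic overview**
- The guaiacyl-side C=C of the heptadienone is cut by a boron-templated (Pabon) aldol condensation, giving a terpenyl vanillin ether and (E)-6-(4-hydroxyphenyl)hex-5-ene-2,4-dione.
- The allylic C1–OAr bond is cut to vanillin plus the π-allyl-Pd species of a cis-configured vinyl epoxide (double inversion).
- The vinyl epoxide comes from P(III) deoxygenation of a 2,3-dioxabicyclo[2.2.2]octene. That endoperoxide comes from a visible-light ¹O2 [4+2] on the ring diene of (+)-α-turmerone, which supplies C6 and the side-chain stereocentre. The C4–O bond made by light survives to the target and dictates the face of the aryl ether.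
- All carbocycles are purchased. Only transient rings are formed: the 1,2-dioxane bridge (step 1), then the oxirane (step 2), which is opened in step 3.

Assumption 1: natural (+)-α-turmerone has the zingiberene/bisacurone-type (1'R,6S) configuration drawn below. It is sold neat and is the main 1,3-diene (about 20–30 %) of food-grade turmeric oil. An enriched cut is sufficient, because ar- and β-turmerone cannot undergo the [4+2] reaction and elute far from the endoperoxide.
Assumption 2: the keto-enol drawn in the target SMILES is the spontaneous H-bonded tautomer of the 1,3-diketone.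
Ring numbering used below: C1 (OAr), C2=C3(Me), C4 (OH), C5H2, C6 (side chain). The α-face is the face anti to the side chain.

**Step 1**
Reactants: 1, (+)-α-turmerone
Product: 2, anti-endoperoxide, (6S)-2-methyl-6-[(1R,4S,7R)-5-methyl-2,3-dioxabicyclo[2.2.2]oct-5-en-7-yl]hept-2-en-4-one (peroxide bridge on the α-face)
Conditions: O2 (1 atm), TPP (0.2 mol %), white LED (hν > 400 nm), CH2Cl2, −30 °C, 1–2 h, stopped at full diene consumption; SiO2 chromatography without amine removes the minor syn isomer
Reagents that add atoms: dioxygen, O=O
Why: This is a type-II photosensitised singlet-oxygen [4+2] cycloaddition (hetero-Diels–Alder endoperoxidation) in which the s-cis ring diene reacts far faster than the electron-poor enone C=C, and O2 adds anti to the purchased C6 substituent (about 2–3:1 expected by analogy with α-phellandrene), setting C1 (R) and C4 (S) together.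

**Step 2**
Reactants: 2, anti-endoperoxide
Product: 3, α-vinyl epoxide, (6S)-2-methyl-6-[(1R,4R,6S)-1-methyl-7-oxabicyclo[4.1.0]hept-2-en-4-yl]hept-2-en-4-one (C3–C4 oxirane on the α-face, C1=C2 alkene)
Conditions: PPh3 (1.05 equiv), THF, 0 °C to rt, 1 h; the solution is used directly in step 3 without work-up
Reagents that add atoms: none (PPh3 only removes one O as Ph3P=O)
Why: This is the phosphine deoxygenation of an unsaturated bicyclic endoperoxide to a 1,3-diene monoepoxide, in which PPh3 inserts into O–O and the phosphonium alkoxide collapses by syn-SN2′ loss of Ph3P=O from C1 (the only C–O bond whose heterolysis puts charge on a methyl-bearing, tertiary allyl terminus) while C4–O⁻ closes on C3, so the photochemically set C4–O bond keeps its (S) configuration and forces the new C3 centre onto the same α-face.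

**Step 3**
Reactants: 3, α-vinyl epoxide (THF solution from step 2); 4, vanillin
Product: 5, 4-{[(1R,4S,6R)-4-hydroxy-3-methyl-6-[(2S)-6-methyl-4-oxohept-5-en-2-yl]cyclohex-2-en-1-yl]oxy}-3-methoxybenzaldehyde (OAr and OH cis, both trans to the side chain)
Conditions: 4 (1.2 equiv), Pd2(dba)3·CHCl3 (2.5 mol %), PPh3 (10 mol %), THF (same flask), 0 °C to rt, 2 h
Reagents that add atoms: vanillin (4), COc1cc(C=O)ccc1O
Why: Proposed new method: a Pd(0)-catalysed cis-1,4-hydroxy-aryloxylation run directly on the phosphine-deoxygenation stream, so that endoperoxide 2 serves overall as a latent cis-1,4-hydroxy/π-allyl synthon, in which Pd(0) ionises the tertiary allylic C3–O bond of 3 with inversion (Pd on the β-face), the released C4 alkoxide deprotonates vanillin (pKa 7.4), and the aryloxide attacks the less substituted distal terminus C1 anti to Pd, i.e. on the α-face, cis to C4–OH and trans to the side chain (double inversion, setting C1 as R), while reversible re-ionisation of any tertiary C3 ether funnels material to the 1,4-product with the trisubstituted alkene; the closest known reaction type is the Tsuji–Trost cis-1,4-opening of unsubstituted cyclopentadiene and cyclohexadiene monoepoxides by phenols and carboxylic acids, which has not been shown with ionisation at a fully substituted epoxide carbon, with attack next to a branched stereocentre, or in relay with an endoperoxide deoxygenation.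

**Step 4**
Reactants: 6, acetylacetone (3 equiv); 7, 4-hydroxybenzaldehyde
Product: 8, (5E)-6-(4-hydroxyphenyl)hex-5-ene-2,4-dione
Conditions: B2O3, B(On-Bu)3, n-BuNH2 (cat.), EtOAc, 70 °C; then 0.4 M HCl, 50 °C
Reagents that add atoms: none (all product atoms come from 6 and 7; H2O is lost)
Why: In this Pabon mono-condensation, boron chelation blocks the central carbon so the amine-catalysed aldol/dehydration occurs at a terminal CH3, and excess acetylacetone suppresses double condensation, giving the E-enone.

**Step 5**
Reactants: 5, terpenyl vanillin ether; 8, half-curcuminoid
Product: 9, demethoxybisabolocurcumin ether (target)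
Conditions: 8, B2O3 (0.7 equiv), EtOAc, 70 °C, 45 min; then 5 (1 equiv), B(On-Bu)3 (2 equiv), n-BuNH2 (0.3 equiv), 40 °C, 12 h; then 5 % aq. citric acid, rt
Reagents that add atoms: none (all product atoms come from 5 and 8; H2O is lost)
Why: In this Pabon condensation only the boron-chelated diketone of 8 is activated at its remaining CH3, so the terpene enone stays a spectator, the C4–OH is only reversibly borylated, E1cB dehydration gives the E-alkene, and a citric acid work-up at rt is used instead of warm HCl to spare the ionisable allylic aryl ether, with no stereocentre touched.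

**Compound list**

| No. | Name | SMILES | Role |
|---|---|---|---|
| 1 | (+)-α-turmerone, (6S)-2-methyl-6-[(1R)-4-methylcyclohexa-2,4-dien-1-yl]hept-2-en-4-one | CC1=CC[C@@H](C=C1)[C@@H](C)CC(=O)C=C(C)C | starting material |
| 2 | anti-endoperoxide (1R,4S,7R; side chain 6S) | CC1=C[C@@H]2OO[C@H]1C[C@@H]2[C@@H](C)CC(=O)C=C(C)C | intermediate |
| 3 | α-vinyl epoxide, (6S)-2-methyl-6-[(1R,4R,6S)-1-methyl-7-oxabicyclo[4.1.0]hept-2-en-4-yl]hept-2-en-4-one | C1=C[C@@]2(C)O[C@H]2C[C@@H]1[C@@H](C)CC(=O)C=C(C)C | intermediate |
| 4 | vanillin | COc1cc(C=O)ccc1O | starting material |
| 5 | (1R,4S,6R,2'S)-terpenyl vanillin ether | COc1cc(C=O)ccc1O[C@H]1C=C(C)[C@@H](O)C[C@@H]1[C@@H](C)CC(=O)C=C(C)C | intermediate |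
| 6 | acetylacetone | CC(=O)CC(C)=O | starting material |
| 7 | 4-hydroxybenzaldehyde | O=Cc1ccc(O)cc1 | starting material |
| 8 | (5E)-6-(4-hydroxyphenyl)hex-5-ene-2,4-dione | CC(=O)CC(=O)/C=C/c1ccc(O)cc1 | intermediate |
| 9 | demethoxybisabolocurcumin ether | COc1cc(/C=C/C(O)=C/C(=O)/C=C/c2ccc(O)cc2)ccc1O[C@H]1C=C(C)[C@@H](O)C[C@@H]1[C@@H](C)CC(=O)C=C(C)C | target |

**Total steps:** 5. Steps 2 and 3 share one flask, so four products are isolated. **Longest linear sequence:** 4 (steps 1, 2, 3, 5).

**Steps most likely to fail**

1. **Step 3 (new method).**
   - Risks: Pd must bind on the face syn to the side chain, so ionisation may be slow. Pd may isomerise 3 to a dienol/enone or aromatise it to ar-turmerone. Some 1,2-attack at C3 may persist.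
   - Fallback (known chemistry, arylating oxygen instead of substituting carbon): reduce 2 with thiourea to the cis-1,4-diol. Mono-silylate the less hindered C4–OH with TBSCl. Couple the C1–OH with 4-bromo-3-methoxybenzaldehyde by Pd-catalysed (bulky biarylphosphine, Cs2CO3) or Ni/photoredox C–O cross-coupling, which leaves the C1–O bond and its configuration untouched. Then desilylate. This replaces steps 2–3 with four steps (+2).
2. **Step 2.**
   - Risks: the deoxygenation may close the wrong way, giving the C1–C2 epoxide. Epoxide 3 is also labile towards loss of water and aromatisation.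
   - Fallback: bypass the peroxide. Mono-epoxidise the more nucleophilic trisubstituted diene C=C of 1 in the dark with DMDO (acetone, −78 to −40 °C). This gives 3 and its β-epimer with unambiguous regiochemistry. Carry both through the Pd opening and separate them as 5. This also removes the dependence on the facial selectivity of step 1.
3. **Step 5.**
   - Risks: the allylic aryl ether may ionise under boron or acid conditions, and aryl scrambling may give symmetric curcuminoids.
   - Fallback: reverse the order of events. Prepare 4''-O-TBS-demethoxycurcumin as its BF2 chelate from 4-(TBSO)benzaldehyde, acetylacetone·BF2 and vanillin, so the diketone is masked and only the guaiacol OH is free. Use it as the O-nucleophile in the Pd opening of 3. Then remove BF2 (aq. MeOH, sodium oxalate) and TBS (TBAF/AcOH) under near-neutral conditions.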